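## Retrosynthetic overview

- The two carbamates come from a macrocyclic 1,14-diol. Its benzylic C–O bonds (C1–O, C14–O) are the key disconnection: a double enantioselective syn-hydration of a macrocyclic (Z,Z)-bis(trisubstituted styrene) sets C1, C2, C14 and C15 at once.
- The (Z,Z)-diene comes from a macrocyclic aryl–alkyl diyne by syn-borylcupration/protonation and Suzuki methylation.
- The diyne is the only ring that is made (the 22-membered [7.7]paracyclophane; both arenes are bought). It forms by head-to-tail Sonogashira cyclodimerisation of a bromoarene/alkyne monomer.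
- In the monomer, C7 is set by copper-catalysed asymmetric conjugate addition of an alkynyl-alkyl Grignard reagent to a cinnamate. The ester arm becomes the 4,4-dichlorobutyl chain by reduction/methylenation and radical hydrodichloromethylation.
- The cinnamate comes from 5-bromoresorcinol by MOM protection, directed lithiation/formylation and Wittig olefination.

Assumption: the ligand antipodes named in steps 5 and 10 give the facial sense stated; if a first run shows the opposite sense, the mirror-image ligand is used and nothing else changes. The route is a paper design and has not been run.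

Macrocycles are named with the natural-product numbering of the [7.7]paracyclophane: bridges C1–C7 and C14–C20, arene carbons 8–13 and 21–26.

## Route

Step 1
Reactants: 1 5-bromobenzene-1,3-diol
Product: 2 1-bromo-3,5-bis(methoxymethoxy)benzene
Conditions: NaH, MOMCl, DMF, 0 °C → rt
Reagents that add atoms: chloromethyl methyl ether, COCCl
Why: Williamson-type O-alkylation of both phenoxides; the MOM groups later direct lithiation and come off under mild acid at the end.

Step 2
Reactants: 2 1-bromo-3,5-bis(methoxymethoxy)benzene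
Product: 4 4-bromo-2,6-bis(methoxymethoxy)benzaldehyde, via aryllithium 3 (not isolated)
Conditions: LiN(i-Pr)2, THF, −78 °C; DMF, −78 → 0 °C; H2O
Reagents that add atoms: N,N-dimethylformamide, CN(C)C=O; lithium diisopropylamide, [Li+].CC(C)[N-]C(C)C (lithium retained only in 3)
Why: Directed ortho-metalation at the position flanked by both MOM ethers (an amide base avoids Br/Li exchange), then formylation with DMF.

Step 3
Reactants: 4 4-bromo-2,6-bis(methoxymethoxy)benzaldehyde
Product: 5 methyl (2E)-3-[4-bromo-2,6-bis(methoxymethoxy)phenyl]prop-2-enoate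
Conditions: Ph3P=CHCO2Me, toluene, 90 °C
Reagents that add atoms: methyl (triphenylphosphoranylidene)acetate, COC(=O)C=P(c1ccccc1)(c1ccccc1)c1ccccc1
Why: Wittig olefination with a stabilised ylide gives the E enoate, the acceptor for step 5.

Step 4
Reactants: 6 ethynyltrimethylsilane; 7 1,4-dibromobutane
Product: 9 (6-bromohex-1-yn-1-yl)trimethylsilane, via lithium acetylide 8 (not isolated)
Conditions: n-BuLi, THF, −78 °C; then 7 (4 equiv), DMPU, −78 °C → rt
Reagents that add atoms: n-butyllithium, [Li]CCCC (lithium retained only in 8)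
Why: SN2 alkylation of the lithium acetylide; the excess of dibromide enforces mono-substitution.

Step 5
Reactants: 5 methyl (2E)-3-[4-bromo-2,6-bis(methoxymethoxy)phenyl]prop-2-enoate; 9 (6-bromohex-1-yn-1-yl)trimethylsilane
Product: 11 methyl (3S)-3-[4-bromo-2,6-bis(methoxymethoxy)phenyl]-9-(trimethylsilyl)non-8-ynoate, via Grignard reagent 10 (not isolated)
Conditions: 9, Mg, Et2O, 35 °C; then 5, CuI (5 mol%), (R)-Tol-BINAP (7.5 mol%), t-BuOMe, −40 °C; H2O
Reagents that add atoms: magnesium, [Mg] (retained only in 10)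
Why: Copper-catalysed asymmetric conjugate addition of a primary alkyl Grignard reagent to an E enoate; the chiral bisphosphine–copper complex delivers the alkyl group to the Si face of C3, which sets the future C7 as S, and the aryl bromide is inert at −40 °C.

Step 6
Reactants: 11 methyl (3S)-3-[4-bromo-2,6-bis(methoxymethoxy)phenyl]-9-(trimethylsilyl)non-8-ynoate
Product: 13 {(7S)-7-[4-bromo-2,6-bis(methoxymethoxy)phenyl]dec-9-en-1-yn-1-yl}trimethylsilane, via aldehyde 12 (not isolated)
Conditions: i-Bu2AlH, CH2Cl2, −78 °C; then Ph3P=CH2 (from Ph3PCH3Br, KN(SiMe3)2, THF), −78 °C → rt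
Reagents that add atoms: methyltriphenylphosphonium bromide, C[P+](c1ccccc1)(c1ccccc1)c1ccccc1.[Br-]
Why: One-pot half-reduction of the ester and Wittig methylenation turns the ester arm into an allyl group; the stereocentre is β to the carbonyl and cannot epimerise.

Step 7
Reactants: 13 {(7S)-7-[4-bromo-2,6-bis(methoxymethoxy)phenyl]dec-9-en-1-yn-1-yl}trimethylsilane
Product: 14 {(7S)-7-[4-bromo-2,6-bis(methoxymethoxy)phenyl]-11,11-dichloroundec-1-yn-1-yl}trimethylsilane
Conditions: BrCHCl2, Ir(ppy)3 (ppy = 2-phenylpyridinato, 1 mol%), Hantzsch ester, 2,4,6-(i-Pr)3C6H2SH (10 mol%), NaHCO3, MeCN, blue LEDs, rt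
Reagents that add atoms: bromodichloromethane, BrC(Cl)Cl
Why: Reductive Kharasch-type radical hydroalkylation under photoredox conditions: the dichloromethyl radical from C–Br cleavage adds to the terminal alkene carbon and the secondary radical takes a hydrogen atom from the thiol/Hantzsch ester, which gives the 4,4-dichlorobutyl chain without touching the aryl bromide, the silyl alkyne or C7.

Step 8
Reactants: 14 {(7S)-7-[4-bromo-2,6-bis(methoxymethoxy)phenyl]-11,11-dichloroundec-1-yn-1-yl}trimethylsilane (two molecules)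
Product: 17 (7S,20S)-7,20-bis(4,4-dichlorobutyl)-9,13,22,26-tetrakis(methoxymethoxy)[7.7]paracyclophane-1,14-diyne, via free alkyne 15 (not isolated), via open-chain dimer 16 (not isolated)
Conditions: PdCl2(MeCN)2 (10 mol%), XPhos (20 mol%), CsF, MeCN/H2O (50:1), 75 °C, syringe-pump addition of 14 (final 1 mM)
Reagents that add atoms: none
Why: Fluoride desilylation with copper-free Sonogashira coupling at high dilution; the para-disposed bromide and alkyne of one molecule cannot reach each other, so two molecules join head to tail and the open-chain dimer closes the 22-membered ring; no stereocentre is involved.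

Step 9
Reactants: 17 (7S,20S)-7,20-bis(4,4-dichlorobutyl)-9,13,22,26-tetrakis(methoxymethoxy)[7.7]paracyclophane-1,14-diyne
Product: 19 (1Z,14Z,7S,20S)-7,20-bis(4,4-dichlorobutyl)-9,13,22,26-tetrakis(methoxymethoxy)-2,15-dimethyl[7.7]paracyclophane-1,14-diene, via bis(alkenylboronate) 18 (not isolated)
Conditions: CuCl (10 mol%), P(p-tol)3 (12 mol%), NaOt-Bu (20 mol%), B2pin2, MeOH, THF, rt; then Pd(PPh3)4 (10 mol%), MeI, aq. K3PO4, sealed tube, 50 °C
Reagents that add atoms: bis(pinacolato)diboron, CC1(C)OB(OC1(C)C)B1OC(C)(C)C(C)(C)O1 (boryl groups retained only in 18); iodomethane, CI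
Why: Copper-catalysed syn-borylcupration/protonation of the aryl alkyne puts boron on the alkyl-bearing carbon cis to the new hydrogen, and Suzuki–Miyaura methylation with retention gives the trisubstituted styrene with aryl and ring chain cis (Z); with only catalytic alkoxide the alkyl chlorides are not borylated.

Step 10
Reactants: 19 (1Z,14Z,7S,20S)-7,20-bis(4,4-dichlorobutyl)-9,13,22,26-tetrakis(methoxymethoxy)-2,15-dimethyl[7.7]paracyclophane-1,14-diene
Product: 21 (1R,2S,7S,14R,15S,20S)-7,20-bis(4,4-dichlorobutyl)-9,13,22,26-tetrakis(methoxymethoxy)-2,15-dimethyl[7.7]paracyclophane-1,14-diol, via bis(boronate) 20 (not isolated)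
Conditions: Cu(OAc)2 (10 mol%), (S)-DTBM-SEGPHOS (11 mol%), HBpin, THF, 45 °C; then NaOH, H2O2, 0 °C → rt
Reagents that add atoms: pinacolborane, [H]B1OC(C)(C)C(C)(C)O1 (boryl group retained only in 20); hydrogen peroxide, OO
Why: Proposed new method: a double CuH-catalysed enantioselective benzylic hydroboration of a macrocyclic (Z)-trisubstituted β,β-dialkyl styrene with in-flask oxidation, in effect a catalytic asymmetric syn-hydration that forms both benzylic C–O bonds; the ligated copper hydride adds across each C1=C2 bond with hydrogen to the fully substituted C2 and copper to benzylic C1 (the preference for a stabilised benzylcopper and for the CH terminus coincide), the ligand selects the alkene face, and syn addition to the Z alkene sets C2 as S and C1 as R together, after which boryl transfer from HBpin and peroxide oxidation both proceed with retention; because the two alkenes are homotopic, a facial error ends up in a separable diastereomer; the closest known reaction type is the CuH/HBpin Markovnikov hydroboration of vinylarenes and β-monosubstituted styrenes, which has not been shown for a trisubstituted styrene or twice on one macrocycle.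

Step 11
Reactants: 21 (1R,2S,7S,14R,15S,20S)-7,20-bis(4,4-dichlorobutyl)-9,13,22,26-tetrakis(methoxymethoxy)-2,15-dimethyl[7.7]paracyclophane-1,14-diol
Product: 23 (1R,2S,7S,14R,15S,20S)-7,20-bis(4,4-dichlorobutyl)-9,13,22,26-tetrakis(methoxymethoxy)-2,15-dimethyl[7.7]paracyclophane-1,14-diyl dicarbamate, via bis(trichloroacetylcarbamate) 22 (not isolated)
Conditions: Cl3CC(O)NCO, CH2Cl2, 0 °C; then K2CO3, MeOH, rt
Reagents that add atoms: trichloroacetyl isocyanate, O=C=NC(=O)C(Cl)(Cl)Cl (trichloroacetyl part retained only in 22)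
Why: Kocovsky carbamoylation: the very electrophilic acyl isocyanate acylates the hindered secondary benzylic alcohols on oxygen without touching C1, and mild methanolysis removes the trichloroacetyl group.

Step 12
Reactants: 23 (1R,2S,7S,14R,15S,20S)-7,20-bis(4,4-dichlorobutyl)-9,13,22,26-tetrakis(methoxymethoxy)-2,15-dimethyl[7.7]paracyclophane-1,14-diyl dicarbamate
Product: 24 (1R,2S,7S,14R,15S,20S)-7,20-bis(4,4-dichlorobutyl)-9,13,22,26-tetrahydroxy-2,15-dimethyl[7.7]paracyclophane-1,14-diyl dicarbamate (CNP0205627.1)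
Conditions: HCl (2 M), MeOH/THF, 40 °C
Reagents that add atoms: none
Why: Acid-catalysed acetal exchange cleaves the four MOM ethers; the primary carbamates and CHCl2 groups tolerate dilute methanolic HCl, and the benzylic C–O bonds sit on an arene with only meta oxygens, so they do not ionise.

## Compound list

1 | 5-bromobenzene-1,3-diol | Oc1cc(O)cc(Br)c1 | starting material
2 | 1-bromo-3,5-bis(methoxymethoxy)benzene | COCOc1cc(Br)cc(OCOC)c1 | intermediate
3 | [4-bromo-2,6-bis(methoxymethoxy)phenyl]lithium | [Li]c1c(OCOC)cc(Br)cc1OCOC | intermediate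
4 | 4-bromo-2,6-bis(methoxymethoxy)benzaldehyde | O=Cc1c(OCOC)cc(Br)cc1OCOC | intermediate
5 | methyl (2E)-3-[4-bromo-2,6-bis(methoxymethoxy)phenyl]prop-2-enoate | COC(=O)/C=C/c1c(OCOC)cc(Br)cc1OCOC | intermediate
6 | ethynyltrimethylsilane | C#C[Si](C)(C)C | starting material
7 | 1,4-dibromobutane | BrCCCCBr | starting material
8 | lithium (trimethylsilyl)acetylide | [Li]C#C[Si](C)(C)C | intermediate
9 | (6-bromohex-1-yn-1-yl)trimethylsilane | C[Si](C)(C)C#CCCCCBr | intermediate
10 | [6-(trimethylsilyl)hex-5-yn-1-yl]magnesium bromide | C[Si](C)(C)C#CCCCC[Mg]Br | intermediate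
11 | methyl (3S)-3-[4-bromo-2,6-bis(methoxymethoxy)phenyl]-9-(trimethylsilyl)non-8-ynoate | C[Si](C)(C)C#CCCCC[C@@H](CC(=O)OC)c1c(OCOC)cc(Br)cc1OCOC | intermediate
12 | (3S)-3-[4-bromo-2,6-bis(methoxymethoxy)phenyl]-9-(trimethylsilyl)non-8-ynal | C[Si](C)(C)C#CCCCC[C@@H](CC=O)c1c(OCOC)cc(Br)cc1OCOC | intermediate
13 | {(7S)-7-[4-bromo-2,6-bis(methoxymethoxy)phenyl]dec-9-en-1-yn-1-yl}trimethylsilane | C[Si](C)(C)C#CCCCC[C@@H](CC=C)c1c(OCOC)cc(Br)cc1OCOC | intermediate
14 | {(7S)-7-[4-bromo-2,6-bis(methoxymethoxy)phenyl]-11,11-dichloroundec-1-yn-1-yl}trimethylsilane | C[Si](C)(C)C#CCCCC[C@@H](CCCC(Cl)Cl)c1c(OCOC)cc(Br)cc1OCOC | intermediate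
15 | 5-bromo-2-[(5S)-1,1-dichloroundec-10-yn-5-yl]-1,3-bis(methoxymethoxy)benzene | C#CCCCC[C@@H](CCCC(Cl)Cl)c1c(OCOC)cc(Br)cc1OCOC | intermediate
16 | open-chain head-to-tail dimer: 5-bromo-2-[(5S)-1,1-dichloro-11-{4-[(5S)-1,1-dichloroundec-10-yn-5-yl]-3,5-bis(methoxymethoxy)phenyl}undec-10-yn-5-yl]-1,3-bis(methoxymethoxy)benzene | C#CCCCC[C@@H](CCCC(Cl)Cl)c1c(OCOC)cc(cc1OCOC)C#CCCCC[C@@H](CCCC(Cl)Cl)c1c(OCOC)cc(Br)cc1OCOC | intermediate
17 | (7S,20S)-7,20-bis(4,4-dichlorobutyl)-9,13,22,26-tetrakis(methoxymethoxy)[7.7]paracyclophane-1,14-diyne | C#1CCCC[C@@H](CCCC(Cl)Cl)c2c(OCOC)cc(cc2OCOC)C#CCCCC[C@@H](CCCC(Cl)Cl)c2c(OCOC)cc(cc2OCOC)C#1 | intermediate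
18 | (1Z,14Z,7S,20S)-7,20-bis(4,4-dichlorobutyl)-9,13,22,26-tetrakis(methoxymethoxy)-2,15-bis(4,4,5,5-tetramethyl-1,3,2-dioxaborolan-2-yl)[7.7]paracyclophane-1,14-diene | COCOc1cc(/C=C(/B4OC(C)(C)C(C)(C)O4)CCCC[C@@H](CCCC(Cl)Cl)c2c(OCOC)cc(cc2OCOC)/C=C(/B2OC(C)(C)C(C)(C)O2)CCCC[C@H]3CCCC(Cl)Cl)cc(OCOC)c13 | intermediate
19 | (1Z,14Z,7S,20S)-7,20-bis(4,4-dichlorobutyl)-9,13,22,26-tetrakis(methoxymethoxy)-2,15-dimethyl[7.7]paracyclophane-1,14-diene | COCOc1cc(/C=C(/C)CCCC[C@@H](CCCC(Cl)Cl)c2c(OCOC)cc(cc2OCOC)/C=C(/C)CCCC[C@H]3CCCC(Cl)Cl)cc(OCOC)c13 | intermediate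
20 | (1R,2S,7S,14R,15S,20S)-7,20-bis(4,4-dichlorobutyl)-9,13,22,26-tetrakis(methoxymethoxy)-2,15-dimethyl-1,14-bis(4,4,5,5-tetramethyl-1,3,2-dioxaborolan-2-yl)[7.7]paracyclophane | C[C@H]1CCCC[C@@H](CCCC(Cl)Cl)c2c(OCOC)cc(cc2OCOC)[C@H](B3OC(C)(C)C(C)(C)O3)[C@@H](C)CCCC[C@@H](CCCC(Cl)Cl)c2c(OCOC)cc(cc2OCOC)[C@@H]1B2OC(C)(C)C(C)(C)O2 | intermediate
21 | (1R,2S,7S,14R,15S,20S)-7,20-bis(4,4-dichlorobutyl)-9,13,22,26-tetrakis(methoxymethoxy)-2,15-dimethyl[7.7]paracyclophane-1,14-diol | C[C@H]1CCCC[C@@H](CCCC(Cl)Cl)c2c(OCOC)cc(cc2OCOC)[C@H](O)[C@@H](C)CCCC[C@@H](CCCC(Cl)Cl)c2c(OCOC)cc(cc2OCOC)[C@@H]1O | intermediate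
22 | bis(N-trichloroacetyl)carbamate of 21 | C[C@H]1CCCC[C@@H](CCCC(Cl)Cl)c2c(OCOC)cc(cc2OCOC)[C@H](OC(=O)NC(=O)C(Cl)(Cl)Cl)[C@@H](C)CCCC[C@@H](CCCC(Cl)Cl)c2c(OCOC)cc(cc2OCOC)[C@@H]1OC(=O)NC(=O)C(Cl)(Cl)Cl | intermediate
23 | (1R,2S,7S,14R,15S,20S)-7,20-bis(4,4-dichlorobutyl)-9,13,22,26-tetrakis(methoxymethoxy)-2,15-dimethyl[7.7]paracyclophane-1,14-diyl dicarbamate | C[C@H]1CCCC[C@@H](CCCC(Cl)Cl)c2c(OCOC)cc(cc2OCOC)[C@H](OC(N)=O)[C@@H](C)CCCC[C@@H](CCCC(Cl)Cl)c2c(OCOC)cc(cc2OCOC)[C@@H]1OC(N)=O | intermediate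
24 | (1R,2S,7S,14R,15S,20S)-7,20-bis(4,4-dichlorobutyl)-9,13,22,26-tetrahydroxy-2,15-dimethyl[7.7]paracyclophane-1,14-diyl dicarbamate (CNP0205627.1) | C[C@H]1CCCC[C@@H](CCCC(Cl)Cl)c2c(O)cc(cc2O)[C@H](OC(N)=O)[C@@H](C)CCCC[C@@H](CCCC(Cl)Cl)c2c(O)cc(cc2O)[C@@H]1OC(N)=O | target

## Step count and risk

Total steps: 12. Longest linear sequence: 11 (steps 1–3 and 5–12, from 1); step 4 is a one-step side branch.

The three steps most likely to fail:

**Step 10 (the new double CuH hydroboration/oxidation).** Hydrocupration of a trisubstituted styrene may be too slow, or the facial selectivity too low. The fallback uses reagent control with a stoichiometric chiral borane (Brown asymmetric hydroboration, known for trisubstituted alkenes). It sets out from 19: isopinocampheylborane made from (+)-α-pinene (freed from its TMEDA adduct with BF3·OEt2), THF, −25 °C, adds boron to C1 and hydrogen to C2 on the same face and gives the bis(isopinocampheylboryl) adduct F6. This is oxidised in the flask with NaOH/H2O2 and comes back to the route at diol 21. The borane from (−)-α-pinene is taken if the facial sense is opposite.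

**Step 8 (one-pot cyclodimerisation).** The coupling is irreversible, so linear and cyclic oligomers may dominate. The fallback builds the dimer stepwise and closes the ring as a unimolecular reaction. It sets out from 14:
- One half is desilylated (K2CO3, MeOH) and isolated as free alkyne 15.
- The other half undergoes aromatic bromide–iodide exchange (CuI, NaI, trans-N,N'-dimethylcyclohexane-1,2-diamine, dioxane, 110 °C) to the aryl iodide F4.
- Sonogashira coupling at rt (PdCl2(PPh3)2, CuI, Et3N, THF) joins the alkyne of 15 only to the iodide of F4 and gives the silylated open-chain dimer F5.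
- F5 is desilylated and cyclised under the conditions of step 8 at 1 mM and comes back to the route at diyne 17.

**Step 5 (catalytic conjugate addition to a cinnamate with two ortho substituents).** The rate or the ee may be low. The fallback replaces catalyst control by an oxazolidinone auxiliary, a method known for 2,6-disubstituted cinnamoyl imides. It sets out from 5:
- LiOH, THF/H2O gives (2E)-3-[4-bromo-2,6-bis(methoxymethoxy)phenyl]prop-2-enoic acid F1.
- Pivaloyl chloride/Et3N, then the lithium salt of (4S)-4-phenyl-1,3-oxazolidin-2-one, give the N-enoyl oxazolidinone F2.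
- Grignard reagent 10 with stoichiometric CuBr·SMe2 (THF/Me2S, −20 °C) adds anti to the phenyl group of the chelated imide (Si face of C3) and gives the (3S)-adduct F3.
- NaOMe, MeOH/THF, 0 °C removes the auxiliary and comes back to the route at ester 11.

## Further compounds

F1 | step 5 | (2E)-3-[4-bromo-2,6-bis(methoxymethoxy)phenyl]prop-2-enoic acid | OC(=O)/C=C/c1c(OCOC)cc(Br)cc1OCOC
F2 | step 5 | (4S)-3-{(2E)-3-[4-bromo-2,6-bis(methoxymethoxy)phenyl]prop-2-enoyl}-4-phenyl-1,3-oxazolidin-2-one | O=C(/C=C/c1c(OCOC)cc(Br)cc1OCOC)N1[C@@H](c2ccccc2)COC1=O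
F3 | step 5 | (4S)-3-{(3S)-3-[4-bromo-2,6-bis(methoxymethoxy)phenyl]-9-(trimethylsilyl)non-8-ynoyl}-4-phenyl-1,3-oxazolidin-2-one | C[Si](C)(C)C#CCCCC[C@@H](CC(=O)N1[C@@H](c2ccccc2)COC1=O)c1c(OCOC)cc(Br)cc1OCOC
F4 | step 8 | {(7S)-11,11-dichloro-7-[4-iodo-2,6-bis(methoxymethoxy)phenyl]undec-1-yn-1-yl}trimethylsilane | C[Si](C)(C)C#CCCCC[C@@H](CCCC(Cl)Cl)c1c(OCOC)cc(I)cc1OCOC
F5 | step 8 | silylated open-chain head-to-tail dimer (16 with SiMe3 on the terminal alkyne) | C[Si](C)(C)C#CCCCC[C@@H](CCCC(Cl)Cl)c1c(OCOC)cc(cc1OCOC)C#CCCCC[C@@H](CCCC(Cl)Cl)c1c(OCOC)cc(Br)cc1OCOC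
F6 | step 10 | bis(isopinocampheylboryl) adduct of 19 (isopinocampheyl from (+)-α-pinene; boron on C1 and C14) | C[C@H]1CCCC[C@@H](CCCC(Cl)Cl)c2c(OCOC)cc(cc2OCOC)[C@H]([BH][C@@H]2C[C@@H]3C[C@H]([C@H]2C)C3(C)C)[C@@H](C)CCCC[C@@H](CCCC(Cl)Cl)c2c(OCOC)cc(cc2OCOC)[C@@H]1[BH][C@@H]1C[C@@H]2C[C@H]([C@H]1C)C2(C)C
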